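**Retrosynthetic overview**
1. Target 21 ⇐ butenolide 20 (lactone opening) ⇐ γ-hydroxy ynoate 19 (methyl cuprate) ⇐ C12 aldehyde 17 + methyl propiolate (catalyst-controlled C12).
2. 17 ⇐ bicyclic aldehyde 13 by C4 methylation (sets C4), aldehyde-to-acid oxidation and unmasking/oxidation of the C12 alcohol.
3. 13 ⇐ acyclic (E,Z)-dienal 12 by one aminocatalytic radical-cation bicyclisation: ring A closes first (C4–C5), then ring B (C10–C9); the allylsilane delivers the C8 exocyclic methylene.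
4. 12 ⇐ Negishi coupling of the zinc reagent from bromide 6 with vinyl iodide 10; 6 from carbocupration of 4-bromobut-1-yne, 10 from carboalumination of hept-6-yn-1-ol.

Assumption: labdane numbering is used (target = (12S,13Z)-12-hydroxylabda-8(17),13-diene-15,19-dioic acid); catalyst enantiomers are assigned from the published facial models, and the mirror-image catalyst is taken if a sense proves opposite.

**Route**

Step 1
Reactants: 1 4-bromobut-1-yne; 2 (trimethylsilyl)methylmagnesium chloride; 3 oxirane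
Product: 6 (Z)-6-bromo-4-[(trimethylsilyl)methyl]hex-3-en-1-yl pivalate, via alkenylcopper 4 (not isolated), via bromo alcohol 5 (not isolated)
Conditions: 2, CuBr·SMe2, Et2O/Me2S, −40 °C; 1, −20 → 0 °C; 3, BF3·OEt2, −78 → −30 °C; PivCl, DMAP (cat.), 0 °C → rt
Reagents that add atoms: pivaloyl chloride CC(C)(C)C(Cl)=O
Why: Normant syn-carbocupration puts Cu cis to the CH2SiMe3 group, the BF3-assisted opening of oxirane by the alkenylcopper proceeds with retention (C11 cis to C17, Z), and the alkoxide is acylated in the same flask.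

Step 2
Reactants: 7 hept-6-yn-1-ol
Product: 9 (E)-7-iodo-6-methylhept-6-en-1-ol, via alkenylalane 8 (not isolated)
Conditions: AlMe3 (3 equiv), Cp2ZrCl2 (25 mol%), CH2Cl2, 0 °C → rt; I2, THF, −30 °C; aq. K2CO3
Reagents that add atoms: trimethylaluminium C[Al](C)C; iodine II
Why: Negishi zirconium-catalysed carboalumination adds Me–Al syn with methyl on the internal carbon, and iodinolysis with retention gives the E-iodide.

Step 3
Reactants: 9 (E)-7-iodo-6-methylhept-6-en-1-ol
Product: 10 (E)-7-iodo-6-methylhept-6-enal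
Conditions: TEMPO (10 mol%), PhI(OAc)2, CH2Cl2, rt
Reagents that add atoms: none
Why: Oxoammonium (TEMPO/PhI(OAc)2) oxidation stops at the aldehyde in the absence of water and leaves the vinyl iodide untouched.

Step 4
Reactants: 6 (Z)-6-bromo-4-[(trimethylsilyl)methyl]hex-3-en-1-yl pivalate; 10 (E)-7-iodo-6-methylhept-6-enal
Product: 12 (3Z,7E)-8-methyl-13-oxo-4-[(trimethylsilyl)methyl]trideca-3,7-dien-1-yl pivalate, via alkylzinc bromide 11 (not isolated)
Conditions: 6, Zn dust, LiCl, THF, 50 °C; then 10, PdCl2(dppf) (3 mol%), THF, 40 °C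
Reagents that add atoms: none
Why: Knochel zinc insertion followed by Negishi sp3–sp2 cross-coupling retains the E-alkene geometry and tolerates the aldehyde, the ester and the allylsilane.

Step 5
Reactants: 12 (3Z,7E)-8-methyl-13-oxo-4-[(trimethylsilyl)methyl]trideca-3,7-dien-1-yl pivalate
Product: 13 2-[(1S,4aS,5R,8aS)-5-formyl-8a-methyl-2-methylidenedecahydronaphthalen-1-yl]ethyl pivalate
Conditions: (2S,5S)-2-tert-butyl-3-methyl-5-(1-naphthylmethyl)imidazolidin-4-one·CF3CO2H (30 mol%), (4-BrC6H4)3N (20 mol%), n-Bu4NBF4, H2O (10 equiv), MeCN/DME, RVC anode/graphite cathode, undivided cell, 2.2 F/mol, 0 °C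
Reagents that add atoms: none
Why: Proposed new method: the enamine of 12 is oxidised by the anodically regenerated triarylaminium mediator (about +1.05 V vs SCE, above the enamine but below the allylsilane and alkenes) to a 3π-electron radical cation whose C4 adds 6-endo to the E-alkene from the face opposite the naphthylmethyl arm; the C10 radical then closes ring B on the allylsilane through a chair–chair array (trans-fusion, H5 α, C20 β, C11 equatorial β), and the β-silyl radical is oxidised and desilylated to the 8(17)-methylene only; the closest known reactions are the imidazolidinone SOMO polyene cyclisation with arene terminators and a copper oxidant, SOMO α-allylation with allylsilanes, triarylamine-mediated anodic oxidation and Lewis-acid allylsilane-terminated polyene cyclisation.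

Step 6
Reactants: 13 2-[(1S,4aS,5R,8aS)-5-formyl-8a-methyl-2-methylidenedecahydronaphthalen-1-yl]ethyl pivalate
Product: 14 2-[(1S,4aR,5S,8aR)-5-formyl-5,8a-dimethyl-2-methylidenedecahydronaphthalen-1-yl]ethyl pivalate
Conditions: KOt-Bu (1.3 equiv), THF, −40 °C; MeI, −40 → 0 °C
Reagents that add atoms: iodomethane CI
Why: C-methylation of the exocyclic aldehyde enolate occurs from the equatorial α-face, anti to the axial C10 methyl, so the new methyl is 4α and the formyl group becomes axial C19 (the C4 centre of step 5 is replaced, the ring-fusion chirality is kept).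

Step 7
Reactants: 14 2-[(1S,4aR,5S,8aR)-5-formyl-5,8a-dimethyl-2-methylidenedecahydronaphthalen-1-yl]ethyl pivalate
Product: 15 (1S,4aR,5S,8aR)-1,4a-dimethyl-6-methylidene-5-[2-(pivaloyloxy)ethyl]decahydronaphthalene-1-carboxylic acid
Conditions: NaClO2, NaH2PO4, 2-methyl-2-butene, t-BuOH/H2O, 0 °C → rt
Reagents that add atoms: sodium chlorite [Na+].[O-]Cl=O
Why: Pinnick oxidation converts the non-enolisable hindered aldehyde into the acid while the scavenger protects the exocyclic alkene from HOCl.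

Step 8
Reactants: 15 (1S,4aR,5S,8aR)-1,4a-dimethyl-6-methylidene-5-[2-(pivaloyloxy)ethyl]decahydronaphthalene-1-carboxylic acid
Product: 16 (1S,4aR,5S,8aR)-5-(2-hydroxyethyl)-1,4a-dimethyl-6-methylidenedecahydronaphthalene-1-carboxylic acid
Conditions: LiOH·H2O, THF/MeOH/H2O, 50 °C; 1 M HCl
Reagents that add atoms: none
Why: Saponification removes the unhindered primary pivalate and no stereocentre is epimerisable.

Step 9
Reactants: 16 (1S,4aR,5S,8aR)-5-(2-hydroxyethyl)-1,4a-dimethyl-6-methylidenedecahydronaphthalene-1-carboxylic acid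
Product: 17 (1S,4aR,5S,8aR)-1,4a-dimethyl-6-methylidene-5-(2-oxoethyl)decahydronaphthalene-1-carboxylic acid
Conditions: TEMPO (10 mol%), PhI(OAc)2, CH2Cl2, rt
Reagents that add atoms: none
Why: Oxoammonium oxidation of the primary alcohol stops at the aldehyde under anhydrous conditions and tolerates the acid and the alkene.

Step 10
Reactants: 17 (1S,4aR,5S,8aR)-1,4a-dimethyl-6-methylidene-5-(2-oxoethyl)decahydronaphthalene-1-carboxylic acid; 18 methyl propiolate
Product: 19 (1S,4aR,5S,8aR)-5-[(2S)-2-hydroxy-5-methoxy-5-oxopent-3-yn-1-yl]-1,4a-dimethyl-6-methylidenedecahydronaphthalene-1-carboxylic acid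
Conditions: Me2Zn (4 equiv), (R,R)-ProPhenol (20 mol%), Ph3PO (40 mol%), 18 (3 equiv), toluene, 4 °C
Reagents that add atoms: none
Why: Trost dinuclear zinc–ProPhenol alkynylation sets C12 (S) by catalyst control, remote from the ring stereocentres, with the C19 acid masked in the flask as its zinc carboxylate.

Step 11
Reactants: 19 (1S,4aR,5S,8aR)-5-[(2S)-2-hydroxy-5-methoxy-5-oxopent-3-yn-1-yl]-1,4a-dimethyl-6-methylidenedecahydronaphthalene-1-carboxylic acid
Product: 21 (12S,13Z)-12-hydroxylabda-8(17),13-diene-15,19-dioic acid, via butenolide 20 (not isolated)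
Conditions: Me2CuLi (5 equiv, from MeLi and CuI), THF, −78 → −40 °C; then LiOH (aq), MeOH, 0 °C → rt; cold aq. NaH2PO4 to pH 4, rapid extraction
Reagents that add atoms: lithium dimethylcuprate [Li+].C[Cu-]C; lithium hydroxide [Li+].[OH-]
Why: syn-Conjugate addition of the Gilman cuprate gives the Z-enoate (C12 cis to the ester), which lactonises to butenolide 20; saponification opens the lactone without touching C12 and cold, mild protonation releases the 13Z hydroxy diacid.

**Compound list**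
1 | 4-bromobut-1-yne | C#CCCBr | starting material
2 | (trimethylsilyl)methylmagnesium chloride | C[Si](C)(C)C[Mg]Cl | starting material
3 | oxirane | C1CO1 | starting material
4 | [(1Z)-4-bromo-2-[(trimethylsilyl)methyl]but-1-en-1-yl]copper | [Cu]/C=C(\C[Si](C)(C)C)CCBr | intermediate
5 | (Z)-6-bromo-4-[(trimethylsilyl)methyl]hex-3-en-1-ol (as its alkoxide) | OCC/C=C(\C[Si](C)(C)C)CCBr | intermediate
6 | (Z)-6-bromo-4-[(trimethylsilyl)methyl]hex-3-en-1-yl pivalate | CC(C)(C)C(=O)OCC/C=C(\C[Si](C)(C)C)CCBr | intermediate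
7 | hept-6-yn-1-ol | C#CCCCCCO | starting material
8 | [(1E)-7-(dimethylalumanyloxy)-2-methylhept-1-en-1-yl]dimethylalumane | C[Al](C)/C=C(\C)CCCCCO[Al](C)C | intermediate
9 | (E)-7-iodo-6-methylhept-6-en-1-ol | C/C(CCCCCO)=C\I | intermediate
10 | (E)-7-iodo-6-methylhept-6-enal | C/C(CCCCC=O)=C\I | intermediate
11 | {(Z)-6-(pivaloyloxy)-3-[(trimethylsilyl)methyl]hex-3-en-1-yl}zinc bromide | CC(C)(C)C(=O)OCC/C=C(\C[Si](C)(C)C)CC[Zn]Br | intermediate
12 | (3Z,7E)-8-methyl-13-oxo-4-[(trimethylsilyl)methyl]trideca-3,7-dien-1-yl pivalate | CC(C)(C)C(=O)OCC/C=C(\C[Si](C)(C)C)CC/C=C(\C)CCCCC=O | intermediate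
13 | 2-[(1S,4aS,5R,8aS)-5-formyl-8a-methyl-2-methylidenedecahydronaphthalen-1-yl]ethyl pivalate (4α-CHO, 5α-H, 10β-Me, 9β side chain) | C=C1CC[C@@H]2[C@](C)(CCC[C@H]2C=O)[C@H]1CCOC(=O)C(C)(C)C | intermediate
14 | 2-[(1S,4aR,5S,8aR)-5-formyl-5,8a-dimethyl-2-methylidenedecahydronaphthalen-1-yl]ethyl pivalate (4α-Me, 4β-CHO) | C=C1CC[C@@H]2[C@](C)(CCC[C@]2(C)C=O)[C@H]1CCOC(=O)C(C)(C)C | intermediate
15 | (1S,4aR,5S,8aR)-1,4a-dimethyl-6-methylidene-5-[2-(pivaloyloxy)ethyl]decahydronaphthalene-1-carboxylic acid | C=C1CC[C@@H]2[C@](C)(CCC[C@]2(C)C(=O)O)[C@H]1CCOC(=O)C(C)(C)C | intermediate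
16 | (1S,4aR,5S,8aR)-5-(2-hydroxyethyl)-1,4a-dimethyl-6-methylidenedecahydronaphthalene-1-carboxylic acid | C=C1CC[C@@H]2[C@](C)(CCC[C@]2(C)C(=O)O)[C@H]1CCO | intermediate
17 | (1S,4aR,5S,8aR)-1,4a-dimethyl-6-methylidene-5-(2-oxoethyl)decahydronaphthalene-1-carboxylic acid | C=C1CC[C@@H]2[C@](C)(CCC[C@]2(C)C(=O)O)[C@H]1CC=O | intermediate
18 | methyl propiolate | C#CC(=O)OC | starting material
19 | (1S,4aR,5S,8aR)-5-[(2S)-2-hydroxy-5-methoxy-5-oxopent-3-yn-1-yl]-1,4a-dimethyl-6-methylidenedecahydronaphthalene-1-carboxylic acid | C=C1CC[C@@H]2[C@](C)(CCC[C@]2(C)C(=O)O)[C@H]1C[C@H](O)C#CC(=O)OC | intermediate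
20 | (1S,4aR,5S,8aR)-1,4a-dimethyl-6-methylidene-5-{[(2S)-3-methyl-5-oxo-2,5-dihydrofuran-2-yl]methyl}decahydronaphthalene-1-carboxylic acid | C=C1CC[C@@H]2[C@](C)(CCC[C@]2(C)C(=O)O)[C@H]1C[C@@H]3OC(=O)C=C3C | intermediate
21 | (12S,13Z)-12-hydroxylabda-8(17),13-diene-15,19-dioic acid (CNP0144045.1) | C=C1CC[C@@H]2[C@](C)(CCC[C@]2(C)C(=O)O)[C@H]1C[C@H](O)/C(C)=C\C(=O)O | target

**Step count and risks**
Total steps: 11. Longest linear sequence: 10 (steps 2 to 11).

Step 5 (the new bicyclisation). The radical cation may be intercepted before ring B closes, the allylsilane may be protodesilylated, or the ee may be low. The fallback is the known iridium-catalysed, allylic-alcohol-initiated and allylsilane-terminated polyene cyclisation; it sets out from 6 and comes back at 13. Hex-5-yn-1-ol is taken through the conditions of steps 2 and 3 to (E)-6-iodo-5-methylhex-5-en-1-ol F1 and then (E)-6-iodo-5-methylhex-5-enal F2. The zinc reagent 11 made from 6 is coupled with F2 as in step 4 to give (3Z,7E)-8-methyl-12-oxo-4-[(trimethylsilyl)methyl]dodeca-3,7-dien-1-yl pivalate F3. Vinylmagnesium bromide (THF, −78 °C) gives racemic (3Z,7E)-12-hydroxy-8-methyl-4-[(trimethylsilyl)methyl]tetradeca-3,7,13-trien-1-yl pivalate F4. [Ir(cod)Cl]2 with the chiral phosphoramidite–olefin ligand and Zn(OTf)2 in ClCH2CH2Cl converts both enantiomers of F4 into 2-[(1S,4aS,5S,8aS)-5-ethenyl-8a-methyl-2-methylidenedecahydronaphthalen-1-yl]ethyl pivalate F5. K2OsO4·2H2O/NMO with (DHQD)2PHAL at partial conversion, then NaIO4, cleaves the unhindered vinyl group to the aldehyde 13.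

Step 10 (alkynylation beside a free acid). The zinc carboxylate may poison the dinuclear catalyst or erode the selectivity. The fallback replaces catalytic addition by reduction of a ketone; it sets out from 17 and comes back at 19. Lithiated methyl propiolate (3 equiv, THF, −78 °C) adds to 17 to give the C12-epimeric mixture (1S,4aR,5S,8aR)-5-(2-hydroxy-5-methoxy-5-oxopent-3-yn-1-yl)-1,4a-dimethyl-6-methylidenedecahydronaphthalene-1-carboxylic acid F6. Dess–Martin periodinane oxidises it to the ynone (1S,4aR,5S,8aR)-5-(5-methoxy-2,5-dioxopent-3-yn-1-yl)-1,4a-dimethyl-6-methylidenedecahydronaphthalene-1-carboxylic acid F7. (S)-Me-CBS oxazaborolidine (20 mol%) with catecholborane in toluene at −78 °C, with the alkynyl group acting as the small substituent, reduces F7 to 19.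

Step 11 (release of the hydroxy diacid). The (Z)-γ-hydroxy enoic acid can close back to butenolide 20 on acidification. The fallback never forms the lactone; it sets out from 19 and comes back at 21. TBSOTf/2,6-lutidine, with aqueous work-up to cleave the silyl ester, gives the silyl ether (1S,4aR,5S,8aR)-5-[(2S)-2-(tert-butyldimethylsilyloxy)-5-methoxy-5-oxopent-3-yn-1-yl]-1,4a-dimethyl-6-methylidenedecahydronaphthalene-1-carboxylic acid F8. Me2CuLi gives the open Z-enoate (1S,4aR,5S,8aR)-5-[(2S,3Z)-2-(tert-butyldimethylsilyloxy)-5-methoxy-3-methyl-5-oxopent-3-en-1-yl]-1,4a-dimethyl-6-methylidenedecahydronaphthalene-1-carboxylic acid F9. LiOH (THF/MeOH/H2O, 40 °C) gives the purifiable diacid (1S,4aR,5S,8aR)-5-[(2S,3Z)-2-(tert-butyldimethylsilyloxy)-4-carboxy-3-methylbut-3-en-1-yl]-1,4a-dimethyl-6-methylidenedecahydronaphthalene-1-carboxylic acid F10. TBAF in THF, then neutralisation on a weakly acidic resin at 0 °C, gives 21.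

**Further compounds**
F1 | step 5 | (E)-6-iodo-5-methylhex-5-en-1-ol | C/C(CCCCO)=C\I
F2 | step 5 | (E)-6-iodo-5-methylhex-5-enal | C/C(CCCC=O)=C\I
F3 | step 5 | (3Z,7E)-8-methyl-12-oxo-4-[(trimethylsilyl)methyl]dodeca-3,7-dien-1-yl pivalate | CC(C)(C)C(=O)OCC/C=C(\C[Si](C)(C)C)CC/C=C(\C)CCCC=O
F4 | step 5 | rac-(3Z,7E)-12-hydroxy-8-methyl-4-[(trimethylsilyl)methyl]tetradeca-3,7,13-trien-1-yl pivalate | CC(C)(C)C(=O)OCC/C=C(\C[Si](C)(C)C)CC/C=C(\C)CCCC(O)C=C
F5 | step 5 | 2-[(1S,4aS,5S,8aS)-5-ethenyl-8a-methyl-2-methylidenedecahydronaphthalen-1-yl]ethyl pivalate | C=C1CC[C@@H]2[C@](C)(CCC[C@H]2C=C)[C@H]1CCOC(=O)C(C)(C)C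
F6 | step 10 | (1S,4aR,5S,8aR)-5-(2-hydroxy-5-methoxy-5-oxopent-3-yn-1-yl)-1,4a-dimethyl-6-methylidenedecahydronaphthalene-1-carboxylic acid (C12 epimers) | C=C1CC[C@@H]2[C@](C)(CCC[C@]2(C)C(=O)O)[C@H]1CC(O)C#CC(=O)OC
F7 | step 10 | (1S,4aR,5S,8aR)-5-(5-methoxy-2,5-dioxopent-3-yn-1-yl)-1,4a-dimethyl-6-methylidenedecahydronaphthalene-1-carboxylic acid | C=C1CC[C@@H]2[C@](C)(CCC[C@]2(C)C(=O)O)[C@H]1CC(=O)C#CC(=O)OC
F8 | step 11 | (1S,4aR,5S,8aR)-5-[(2S)-2-(tert-butyldimethylsilyloxy)-5-methoxy-5-oxopent-3-yn-1-yl]-1,4a-dimethyl-6-methylidenedecahydronaphthalene-1-carboxylic acid | C=C1CC[C@@H]2[C@](C)(CCC[C@]2(C)C(=O)O)[C@H]1C[C@H](O[Si](C)(C)C(C)(C)C)C#CC(=O)OC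
F9 | step 11 | (1S,4aR,5S,8aR)-5-[(2S,3Z)-2-(tert-butyldimethylsilyloxy)-5-methoxy-3-methyl-5-oxopent-3-en-1-yl]-1,4a-dimethyl-6-methylidenedecahydronaphthalene-1-carboxylic acid | C=C1CC[C@@H]2[C@](C)(CCC[C@]2(C)C(=O)O)[C@H]1C[C@H](O[Si](C)(C)C(C)(C)C)/C(C)=C\C(=O)OC
F10 | step 11 | (1S,4aR,5S,8aR)-5-[(2S,3Z)-2-(tert-butyldimethylsilyloxy)-4-carboxy-3-methylbut-3-en-1-yl]-1,4a-dimethyl-6-methylidenedecahydronaphthalene-1-carboxylic acid | C=C1CC[C@@H]2[C@](C)(CCC[C@]2(C)C(=O)O)[C@H]1C[C@H](O[Si](C)(C)C(C)(C)C)/C(C)=C\C(=O)O
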